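If the intermediate goes on to target in a step that needs both partner and second catalyst, and equivalents, loadings and the fraction of partner left stay fixed, its pseudo-first-order constant should grow with the square of [starting material]. I reckoned the flask on that assumption.

| flask | starting material | partner | free catalyst | second catalyst | added ligand | remark | time |
|---|---|---|---|---|---|---|---|
| south-east | 0.12 M | 1.1 equiv | 2 mol% | 13 mol% | 18 mM | run made earlier |  |
| west | 0.50 M | 1.1 equiv | 2 mol% | 13 mol% | 18 mM | run made earlier |  |
| flask | 0.25 M | 1.10 equiv | 2 mol% | 13 mol% | 18 mM |  | 3.0 h |

| run | time / h | target / % | intermediate / % |
|---|---|---|---|
| south-east | 0.667 | 1.8 | 22.6 |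
| south-east | 1.33 | 7.3 | 39.3 |
| south-east | 2.00 | 13.5 | 47.1 |
| south-east | 2.50 | 17.0 | 51.9 |
| west | 0.667 | 45.1 | 29.7 |
| west | 1.33 | 66.5 | 28.5 |
| west | 2.00 | 73.4 | 24.7 |
| west | 2.50 | 76.8 | 22.9 |

(standard deviation of a reading: 0.5 percentage points)

- the reaction counts as stopped when no species that holds the starting material changes by six tenths of a point or more over the second half of the time

- at 3.0 h, what has stopped the reaction, if anything has (the partner has run out first / no working catalyst is left / all of the starting material has reacted / it is still moving)
- target at 3.0 h, in percent of the starting material charged
- intermediate at 3.0 h, in percent of the starting material charged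

I took the target gained per intermediate between the first two readings of each run, divided it by the partner that the balance left, and scaled it by the square. The south-east run gave 1.21 /h for the flask and the west run 0.563 /h. So the time in which intermediate halves by that step at fresh partner, my halving time, came out by my reading between 0.571 h and 1.23 h.

With starting material falling at 0.953 /h, read from both runs, two steps in series gave target 82.9% and 63.1% in the flask. Those answers held partner full, so I put them back, lowered each constant by the mean partner they left, to 0.756 /h and 0.401 /h, and went round once more. My bracket for the flask was target 52.4% to 71.9% and intermediate 22.3% to 41.9%.

The forecast, holding that “The second step is much more sensitive”, said it is still moving, with target 40% and intermediate 55%. Its target stood below my bracket and its intermediate above it.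

The flask gave it is still moving, with target 55.2% and intermediate 39.6%, both inside the bracket.

    starting material + free catalyst → free catalyst + intermediate (k = 0.0990 /M/s)
    partner + second catalyst + intermediate → second catalyst + target (k = 0.0380 /M²/s)
    2 partner → self-condensation product (k = 2.00 × 10⁻⁴ /M/s)
    free catalyst + added ligand ⇌ idle complex, settled at all times (K = 51.0 /M)

In the flask at 0.651 h, with partner no longer fresh, the half-life of intermediate by the second step was 0.82 h, longer than the 0.571 h I had reckoned for fresh partner but short against 3.0 h. Scaled by the square to the neighbouring flask with 0.062 M of starting material, equivalents and loadings held, my halving time at fresh partner became 9.29 h, long against 3.0 h, and that flask held target 4.89% beside intermediate 45.6% at 3.00 h.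

The runs come from a simulation for substances that don't exist, noise included.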